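**Retrosynthetic overview**
- The target is a 2H-chromen-7(8H)-one. Ring A is the acylated, gem-dimethylated trione carbocycle (C4a, C5–C8, C8a) and ring B the 2H-pyran (O1, C2, C3, C4, C4a, C8a). The strategy rests on ring B being the sum of the C8a-oxygen/C4a edge of ring A, a single carbon (C4) and a C2–C3 alkene unit whose C2 carries methyl and 4-methylpent-3-enyl.
- The C3=C4 double bond is introduced last, by dehydrogenation of the 3,4-dihydro compound.
- Ring B of the dihydro compound is assembled in one pot from the acyl trione, formaldehyde and 2,6-dimethylhepta-1,5-diene: Knoevenagel condensation (C4a–C4), then inverse-demand oxa-Diels–Alder reaction (C4–C3, O1–C2) under a chiral confined Brønsted acid, which sets C2.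
- The acyl trione comes from dearomative gem-dimethylation of the acylphloroglucinol, itself made by Friedel–Crafts acylation of phloroglucinol with (R)-2-methylbutanoyl chloride (source of the side-chain stereocentre). The diene comes from Wittig methylenation of 6-methylhept-5-en-2-one.
- Ring order: ring A (from the aromatic ring, dearomatised) first, ring B second.

Key step: step 5

Remark: β-triketone units are drawn as the enol tautomer hydrogen-bonded to the acyl carbonyl (all tautomers count as one compound), (R)-2-methylbutanoic acid is taken as available in high enantiomeric purity, and the hand of the chiral acid that leads to 2R is to be fixed by experiment.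

**Step 1**
Reactants: 1 (R)-2-methylbutanoic acid
Product: 2 (R)-2-methylbutanoyl chloride
Conditions: (COCl)2, cat. DMF, CH2Cl2, 0 °C → rt; careful concentration, used directly
Reagents that add atoms: oxalyl chloride, ClC(=O)C(=O)Cl
Why: Acid chloride formation through the catalytic chloroiminium species runs without base, so the α-stereocentre is neither enolised nor lost through a ketene and should stay R.

**Step 2**
Reactants: 2 (R)-2-methylbutanoyl chloride; 3 phloroglucinol (benzene-1,3,5-triol)
Product: 4 (R)-2-methyl-1-(2,4,6-trihydroxyphenyl)butan-1-one
Conditions: AlCl3, PhNO2/CH2Cl2, 0 °C → rt; aq. HCl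
Reagents that add atoms: none
Why: Friedel–Crafts C-acylation of the strongly activated triol should stop after one acyl group because the product ring is deactivated, and the mild temperature is chosen so that the α-stereocentre of the aluminium-bound aryl ketone is not enolised.

**Step 3**
Reactants: 4 (R)-2-methyl-1-(2,4,6-trihydroxyphenyl)butan-1-one
Product: 5 3,5-dihydroxy-6,6-dimethyl-2-[(2R)-2-methylbutanoyl]cyclohexa-2,4-dien-1-one
Conditions: NaOMe (3 equiv), MeI (2.2 equiv), MeOH, 0 °C → rt; aq. HCl
Reagents that add atoms: iodomethane, CI
Why: Dearomative double C-methylation of the phloroglucinol polyanion at one ring carbon is the established access to acylfilicinic acids, the product being held as a stabilised vinylogous-acid anion, and the acyl α-carbon is not deprotonated in the polyanion, so it should stay R.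

**Step 4**
Reactants: 6 6-methylhept-5-en-2-one
Product: 7 2,6-dimethylhepta-1,5-diene
Conditions: Ph3PCH3Br, KOtBu, Et2O, 0 °C → rt; distillation
Reagents that add atoms: methyltriphenylphosphonium bromide, C[P+](c1ccccc1)(c1ccccc1)c1ccccc1.[Br-]
Why: Wittig methylenation of the methyl ketone with the non-stabilised ylide should give the 1,1-disubstituted alkene and leave the trisubstituted alkene untouched.

**Step 5**
Reactants: 5 3,5-dihydroxy-6,6-dimethyl-2-[(2R)-2-methylbutanoyl]cyclohexa-2,4-dien-1-one; 7 2,6-dimethylhepta-1,5-diene; 8 formaldehyde (as paraformaldehyde)
Product: 11 (2R)-5-hydroxy-2,8,8-trimethyl-6-[(2R)-2-methylbutanoyl]-2-(4-methylpent-3-en-1-yl)-3,4-dihydro-2H-chromen-7(8H)-one, via hydroxymethyl trione 9 (not isolated), via methylene trione 10 (not isolated)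
Conditions: chiral IDPi (N-triflyl imidodiphosphorimidate from a 3,3'-diaryl-BINOL, 5 mol%), (CH2O)n (1.1 equiv), 7 (3 equiv), 5 Å MS, CHCl3, −20 → 0 °C
Reagents that add atoms: none
Why: Proposed new method: the chiral acid activates formaldehyde for attack by the enol carbon C4a of 5 (aldol stage of the Knoevenagel condensation, C4a–C4) and then ionises the hydroxymethyl group of 9, so that water is lost and the methylene trione 10 arises as a hydrogen-bonded, partly protonated 1-oxadiene (O=C8a–C4a=C4H2) inside the chiral pocket, where it should add the 1,1-disubstituted alkene of 7 in an asynchronous inverse-electron-demand [4+2] cycloaddition that joins the alkene CH2 to C4 and the C8a oxygen to the tertiary carbon (C4–C3 and O1–C2). The closest known reactions are the thermal, racemic domino Knoevenagel/hetero-Diels–Alder reactions of cyclic 1,3-diones with formaldehyde and alkenes and the chiral Brønsted acid-controlled [4+2] cycloadditions of ortho-quinone methides with 1,1-disubstituted styrenes; what is new is enantiocontrol with an alkene that carries two alkyl groups. Ring B (a six-membered dihydropyran) is closed by this intermolecular [4+2] cycloaddition, four atoms coming from the oxadiene and two from the alkene, suprafacially on both partners. The stereocentre C2 is set under catalyst control: the confined counter-anion covers one face of the bound oxadiene and its narrow cavity is expected to accept the methyl group but not the 4-methylpent-3-enyl chain pointing inwards, so that one alkene face is presented and C2 should form as R, while the distant acyl stereocentre is not touched and is not expected to influence the outcome. The step needs the C8a and not the C5 oxygen as diene terminus (secured because the C5 oxygen stays as the enol chelated to the acyl carbonyl), reaction at the 1,1-disubstituted and not the trisubstituted alkene (secured by the unhindered CH2 terminus and the narrow active site), bonding of oxygen to the more substituted alkene carbon (secured because that carbon carries the developing positive charge) and one alkene face (catalyst); it also needs the uncatalysed cycloaddition to be slow, which is why 10 is generated only at the acid and at low temperature.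

**Step 6**
Reactants: 11 (2R)-5-hydroxy-2,8,8-trimethyl-6-[(2R)-2-methylbutanoyl]-2-(4-methylpent-3-en-1-yl)-3,4-dihydro-2H-chromen-7(8H)-one
Product: 12 (2R)-5-hydroxy-2,8,8-trimethyl-6-[(2R)-2-methylbutanoyl]-2-(4-methylpent-3-en-1-yl)-2H-chromen-7(8H)-one
Conditions: DDQ (1.3 equiv), 1,4-dioxane, 80 °C
Reagents that add atoms: none
Why: This is the known DDQ dehydrogenation of a dihydropyran fused to an enolised 1,3-dicarbonyl unit (chroman to 2H-chromene), in which hydride leaves C4, the cation is stabilised by O1 through C4a=C8a and loss of a proton from C3 gives the C3=C4 alkene, while the quaternary C2 and the acyl stereocentre are not involved.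

**Compound list**
1 | (R)-2-methylbutanoic acid | CC[C@@H](C)C(=O)O | starting material
2 | (R)-2-methylbutanoyl chloride | CC[C@@H](C)C(=O)Cl | intermediate
3 | phloroglucinol (benzene-1,3,5-triol) | Oc1cc(O)cc(O)c1 | starting material
4 | (R)-2-methyl-1-(2,4,6-trihydroxyphenyl)butan-1-one | CC[C@@H](C)C(=O)c1c(O)cc(O)cc1O | intermediate
5 | 3,5-dihydroxy-6,6-dimethyl-2-[(2R)-2-methylbutanoyl]cyclohexa-2,4-dien-1-one | CC[C@@H](C)C(=O)C1=C(O)C=C(O)C(C)(C)C1=O | intermediate
6 | 6-methylhept-5-en-2-one | CC(=O)CCC=C(C)C | starting material
7 | 2,6-dimethylhepta-1,5-diene | C=C(C)CCC=C(C)C | intermediate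
8 | formaldehyde (used as paraformaldehyde) | C=O | starting material
9 | 3,5-dihydroxy-4-(hydroxymethyl)-6,6-dimethyl-2-[(2R)-2-methylbutanoyl]cyclohexa-2,4-dien-1-one (hydroxymethyl trione) | CC[C@@H](C)C(=O)C1=C(O)C(CO)=C(O)C(C)(C)C1=O | intermediate
10 | 5-hydroxy-2,2-dimethyl-6-methylidene-4-[(2R)-2-methylbutanoyl]cyclohex-4-ene-1,3-dione (methylene trione) | CC[C@@H](C)C(=O)C1=C(O)C(=C)C(=O)C(C)(C)C1=O | intermediate
11 | (2R)-5-hydroxy-2,8,8-trimethyl-6-[(2R)-2-methylbutanoyl]-2-(4-methylpent-3-en-1-yl)-3,4-dihydro-2H-chromen-7(8H)-one | CC[C@@H](C)C(=O)C1=C(O)C2=C(O[C@](C)(CCC=C(C)C)CC2)C(C)(C)C1=O | intermediate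
12 | (2R)-5-hydroxy-2,8,8-trimethyl-6-[(2R)-2-methylbutanoyl]-2-(4-methylpent-3-en-1-yl)-2H-chromen-7(8H)-one | CC[C@@H](C)C(=O)C1=C(O)C2=C(O[C@](C)(CCC=C(C)C)C=C2)C(C)(C)C1=O | target

**Step count**
Total steps: 6. Longest linear sequence: 5 steps (steps 1, 2, 3, 5 and 6); step 4 is a one-step branch.

**Steps most likely to fail**

Step 5 (three-component Knoevenagel/oxa-Diels–Alder reaction). The main risk is poor facial discrimination at the alkene, since methyl and the chain are both unbranched where they join the alkene carbon. Further risks are leakage through the uncatalysed cycloaddition, Michael capture of the oxadiene by unreacted trione, cycloaddition at the trisubstituted alkene, and Prins-type attack of activated formaldehyde on the diene.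
Fallback, setting out from 5: condensation with citral (3,7-dimethylocta-2,6-dienal) under ethylenediammonium diacetate in MeOH or toluene (Knoevenagel condensation) should give the alkylidene trione (1-oxatriene) F1. This closes by thermal oxa-6π electrocyclisation between the C8a oxygen and the methyl-bearing carbon to the 2H-chromene, with the C3=C4 alkene already in place. C2 is not controlled on this path, so 12 would form together with its (2S)-epimer F2, and the two diastereomers would be separated by preparative HPLC on a chiral stationary phase. The fallback comes back to the route at 12, and step 6 is then not needed.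

Step 6 (dehydrogenation). Hydride abstraction from the electron-poor vinylogous ester may be slow, and the C4 cation may be captured by the side-chain alkene before the proton at C3 is lost.
Fallback, setting out from 5: the oxidation is moved to an open-chain precursor. C-alkylation at the free ring carbon with geranyl bromide (NaOMe, MeOH, 0 °C) should give the 4-geranyl trione F3. Its ring-bound CH2 is flanked by the enol and an alkene, and PhI(OAc)2 with catalytic TEMPO in THF should remove the enol hydrogen and one hydrogen of this CH2. The resulting 1-oxatriene F1 electrocyclises to 12 and its (2S)-epimer F2, which are separated by preparative HPLC on a chiral stationary phase. The fallback comes back to the route at 12.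

Step 3 (dearomative dimethylation). The number and position of the methyl groups may not be controlled: single C-methylation with retained aromaticity, methylation at the second free ring carbon, and O-methylation all compete.
Fallback, setting out from 3: two ring positions are blocked first. Double acetylation (Ac2O, BF3·OEt2) gives 2,4-diacetylphloroglucinol F4. NaOMe/MeI in MeOH can then methylate only the one remaining ring carbon, giving 2,4-diacetyl-3,5-dihydroxy-6,6-dimethylcyclohexa-2,4-dien-1-one F5. Twofold retro-Claisen deacetylation in hot aqueous H2SO4 gives filicinic acid F6. AlCl3-mediated C-acylation of F6 with 2 in PhNO2 comes back to the route at 5.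

**Further compounds**
F1 | step 5 | 6-(3,7-dimethylocta-2,6-dien-1-ylidene)-5-hydroxy-2,2-dimethyl-4-[(2R)-2-methylbutanoyl]cyclohex-4-ene-1,3-dione (alkene geometry not fixed) | CC[C@@H](C)C(=O)C1=C(O)C(=CC=C(C)CCC=C(C)C)C(=O)C(C)(C)C1=O
F2 | step 5 | (2S)-5-hydroxy-2,8,8-trimethyl-6-[(2R)-2-methylbutanoyl]-2-(4-methylpent-3-en-1-yl)-2H-chromen-7(8H)-one | CC[C@@H](C)C(=O)C1=C(O)C2=C(O[C@@](C)(CCC=C(C)C)C=C2)C(C)(C)C1=O
F3 | step 6 | 4-[(2E)-3,7-dimethylocta-2,6-dien-1-yl]-3,5-dihydroxy-6,6-dimethyl-2-[(2R)-2-methylbutanoyl]cyclohexa-2,4-dien-1-one | CC[C@@H](C)C(=O)C1=C(O)C(C/C=C(\C)CCC=C(C)C)=C(O)C(C)(C)C1=O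
F4 | step 3 | 2,4-diacetylphloroglucinol | CC(=O)c1c(O)cc(O)c(C(C)=O)c1O
F5 | step 3 | 2,4-diacetyl-3,5-dihydroxy-6,6-dimethylcyclohexa-2,4-dien-1-one | CC(=O)C1=C(O)C(C(C)=O)=C(O)C(C)(C)C1=O
F6 | step 3 | filicinic acid (3,5-dihydroxy-4,4-dimethylcyclohexa-2,5-dien-1-one) | CC1(C)C(O)=CC(=O)C=C1O
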